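## Structural features

The target 12 is a 7-deoxy 8-O-4' neolignan. Ring A (4-hydroxy-3-methoxyphenyl) carries a three-carbon chain C7–C8–C9, and the oxygen on C8 is bonded to C4 of ring B, a benzene ring with methoxy groups at C3 and C5 and an allyl group at C1. There are no rings beyond the two arenes, and the two halves are joined only through the C7–C8 bond and the C8–O–C4 ether bridge. C8 is the single stereocentre (S) and has no stereogenic neighbour, so the whole stereochemical problem is one secondary alkyl aryl ether carbon flanked by a methyl group and a benzylic CH2. The fragile groups are the terminal allyl group (it migrates into conjugation under strong base or metal hydrides and would not survive hydrogenation), the free phenol of ring A and, among the intermediates, any arylacetaldehyde. The real difficulty is the C8–O–aryl bond: the oxygen lies between two ortho methoxy groups, so the ring B phenol is a poor nucleophile for substitution at a secondary carbon, and C8 with its benzylic neighbour C7 eliminates easily. The key step reverses this polarity and uses the para relation between the ether carbon C4 and the allyl-bearing carbon C1 of ring B: a formyl group at C1 makes a fluoride at C4 displaceable by the C8 alkoxide, so the C8–O bond arrives ready-made and only the aryl C4–O bond is formed. The formyl carbon then becomes the benzylic carbon of the allyl group.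

## Logic of the disconnections

12 is cut at the terminal C=C bond of the allyl group, which leads back to 11. The alkene is placed last so that it meets neither the acid of the unmasking step nor the alkoxide of the ether formation. The forward step must olefinate an enolisable aldehyde in the presence of a free phenol, so a small, reactive one-carbon ylide in excess is required.

11 is traced to 9 by two functional-group changes in one operation: the aldehyde comes from a methyl enol ether and the phenol from its methoxymethyl acetal, with 10 as the intermediate in the flask. One acid treatment thus replaces two steps. The demand is that the C8–O ether and the new aldehyde tolerate aqueous acid; the ether is secondary and not benzylic, so it should.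

9 is cut at its enol ether C=C bond, which leads back to 8. This one-carbon homologation is what turns the activating formyl carbon into the future benzylic carbon. It places no stereochemical demand, because both alkene isomers converge in the next step.

8 is cut at the aryl C4–O bond of ring B into 5 (reacting as 7) and 6. The oxygen nucleophile is already attached to C8, so the stereocentre is a spectator and no substitution at a hindered secondary carbon is needed. The molecule falls into two fragments of similar size. The forward step must make the alkoxide attack the fluorine-bearing carbon faster than it reacts with the aldehyde.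

5 is cut at the bond between ring A and C7 into 2 (reacting as 4) and 3. The C8 stereocentre then comes intact from a cheap chiral-pool epoxide, and ring A enters as an aryl nucleophile. The forward step must open the epoxide only at its CH2 terminus.

2 is traced to 1 by removal of the protecting group. The phenol proton would quench the organomagnesium reagent, and a phenoxide would compete as a nucleophile in the ether formation. The methoxymethyl group is chosen because it is inert to magnesium, alkoxide and ylide and leaves in the same acid step that frees the aldehyde. A silyl ether could migrate to the alkoxide, and a benzyl ether could not be removed by hydrogenolysis without reducing the allyl group.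

## Other disconnections considered

Alternative 1: The cut is the C7–C8 bond. Racemic 5-allyl-2-(1-chloroethoxy)-1,3-dimethoxybenzene A1 and [3-methoxy-4-(triisopropylsilyloxy)benzyl]zinc chloride A2 would be coupled with NiBr2(dme) and a chiral pybox ligand to give the silyl ether A3 of the target, and fluoride would then free the phenol.
- Mechanism: low-valent nickel abstracts chloride from either enantiomer of A1 to give the same oxygen-stabilised C8 radical, and the chiral benzylnickel complex captures it and reductively eliminates. The stereocentre is therefore created under catalyst control from racemic material.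
- In favour: both rings are complete, the allyl group is in place from the start, ring B needs no functional-group change, and the hindered aryl ether bond is made at an achiral stage. On convergence this is better than the chosen plan, and on the longest linear sequence it is about equal.
- Against: A1 is an oxocarbenium precursor, so Lewis-acidic zinc could bring about direct, uncatalysed substitution to racemic product. Enantiocontrol would rest on the catalyst distinguishing a methyl group from a bulky 2,6-dimethoxyaryloxy group at a radical centre with no coordinating group. A1 also hydrolyses and loses HCl readily, and the terminal alkene would have to survive nickel hydride species.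
- Comparison: the chosen plan buys its configuration from the chiral pool and never touches C8, whereas this route has to earn its enantiomeric purity in a demanding substrate class.

Alternative 2: The cut is the C7–H bond, after the C8–O bond has been made by phenoxide alkylation next to a ketone. Racemic 2-(4-allyl-2,6-dimethoxyphenoxy)-1-[3-methoxy-4-(methoxymethoxy)phenyl]propan-1-one A4 epimerises at C8 through its enol. A ketoreductase with NADPH would reduce only the 8S ketone and give (1R,2S)-2-(4-allyl-2,6-dimethoxyphenoxy)-1-[3-methoxy-4-(methoxymethoxy)phenyl]propan-1-ol A5. The C7 hydroxyl would then be removed by ionic hydrogenation, which also cleaves the acetal.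
- In favour: the hindered C8–O bond forms by a reliable SN2 reaction at a carbonyl-activated carbon, which is better than the chosen plan's attack on a crowded aryl fluoride. The allyl group is present from the start, so no formyl-to-allyl conversion is needed. A dynamic kinetic resolution can in principle convert all of the racemate.
- Against: the C7 oxygen and the C7 stereocentre are absent from 12, so they are made only to be destroyed. The deoxygenation passes through a para-alkoxybenzyl cation next to C8, which can lose the C8 proton to an enol ether and so endanger the only stereocentre. The enzyme must accept a ketone with two bulky flanks, and epimerisation must outrun reduction of the wrong enantiomer.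
- Comparison: the step count is about equal to that of the chosen plan, the redox economy is worse, and the configurational safety of C8 is lower.

Alternative 3: The cut is the pair of C8–H and C7–H bonds. (Z)-2-(4-Bromo-2,6-dimethoxyphenoxy)-3-[3-methoxy-4-(methoxymethoxy)phenyl]prop-2-enoic acid A6 would be hydrogenated with H2 and Ru(OAc)2(BINAP), the carboxylate holding the olefin on ruthenium, to give (R)-2-(4-bromo-2,6-dimethoxyphenoxy)-3-[3-methoxy-4-(methoxymethoxy)phenyl]propanoic acid A7.
- In favour: carboxylate-directed hydrogenation of alpha-oxygenated cinnamic acids is a mature reaction type with a predictable sense of induction. A6 is assembled by condensation at an achiral stage, so the crowded aryl ether is again made without stereochemical constraint. In predictability it comes close to the chosen plan, and in the ease of the aryl ether bond it is better.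
- Against: the carboxyl carbon must afterwards be taken down to a methyl group (reduction, sulfonate, hydride). The allyl group must be attached late by cross-coupling at the bromide because it would not survive H2. The bulky aryloxy group on the olefin may slow turnover, and the bromide may be partly reduced.
- Comparison: the route would need about ten steps against six, so it is clearly inferior in step economy, and it uses four functional-group adjustments that the chosen plan avoids.

Key step: step 3

Remark: 6 is taken as a purchasable building block. The configurational chain is self-consistent. The S epoxide 3 gives the S carbinol 5 because the ring CH2 keeps its CIP rank when it becomes CH2Ar, and 5 gives the S ether 8 and S target 12 because the C8–O bond is never broken. No structure needs correcting; the refinements concern the way the alkoxide is generated and used in step 3.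

## Route

Step 1
Reactants: 1 4-bromo-2-methoxyphenol
Product: 2 4-bromo-2-methoxy-1-(methoxymethoxy)benzene
Conditions: MOMCl, iPr2NEt, CH2Cl2, 0 °C to rt
Reagents that add atoms: chloromethyl methyl ether, COCCl
Why: O-alkylation of the phenol with a highly reactive alpha-chloro ether (methoxymethyl protection); the acetal is inert to magnesium, alkoxide and ylide and is removed in the acid step 5.

Step 2
Reactants: 2 4-bromo-2-methoxy-1-(methoxymethoxy)benzene; 3 (S)-2-methyloxirane
Product: 5 (S)-1-[3-methoxy-4-(methoxymethoxy)phenyl]propan-2-ol, via arylmagnesium bromide 4 (not isolated)
Conditions: Mg (I2 cat.), THF, 40 °C; then CuI (10 mol %), 3, −30 to 0 °C; aq. NH4Cl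
Reagents that add atoms: none
Why: Magnesium insertion gives 4, and catalysis by monovalent copper makes an aryl cuprate that opens the epoxide by SN2 attack at the unsubstituted CH2 (copper-catalysed Grignard epoxide opening). The oxygen-bearing carbon of 3 is not touched, so its configuration is carried over and the descriptor stays S.

Step 3
Reactants: 5 (S)-1-[3-methoxy-4-(methoxymethoxy)phenyl]propan-2-ol; 6 4-fluoro-3,5-dimethoxybenzaldehyde
Product: 8 4-{[(2S)-1-[3-methoxy-4-(methoxymethoxy)phenyl]propan-2-yl]oxy}-3,5-dimethoxybenzaldehyde, via potassium alkoxide 7 (not isolated)
Conditions: KN(SiMe3)2 (0.95 equiv), 18-crown-6, THF, −40 °C; then 6 (1.2 equiv), −40 to 0 °C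
Reagents that add atoms: none
Why: Addition–elimination (SNAr): alkoxide 7 adds to the fluorine-bearing C4 of 6 to give a Meisenheimer anion whose charge is delocalised through C1 into the formyl oxygen, and loss of fluoride restores the arene. The closest known reaction type is the etherification of 4-fluorobenzaldehydes and other para-acceptor aryl fluorides by metal alkoxides, including the retentive arylation of enantiopure secondary alkoxides. No ring closes. No stereocentre is created: the C8–O bond of 7 is never broken and C8 has no acidic hydrogen, so the S configuration passes unchanged into 8, and the descriptor stays S because the order O > CH2Ar > CH3 is the same in 5 and 8. The selectivity needed is chemoselectivity for the C–F carbon over the carbonyl group; site selectivity is secured by the substrate, since fluoride is the only nucleofuge and the only substituent para to the acceptor, while the methoxy groups sit meta to it. Hemiacetal formation at the aldehyde is reversible and drains into the irreversible fluoride loss, whereas hydride transfer from the carbinol C–H needs a metal-templated six-membered transition state, which is disfavoured by sequestering K+ with 18-crown-6 and by the low temperature. The slight deficit of KN(SiMe3)2 relative to 5 ensures that no free amide base reaches the aldehyde. Fluoride is chosen because addition is rate-limiting and the polarised C–F bond makes the crowded C4 the most electrophilic ring carbon.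

Step 4
Reactants: 8 4-{[(2S)-1-[3-methoxy-4-(methoxymethoxy)phenyl]propan-2-yl]oxy}-3,5-dimethoxybenzaldehyde
Product: 9 (E/Z)-2-{[(2S)-1-[3-methoxy-4-(methoxymethoxy)phenyl]propan-2-yl]oxy}-1,3-dimethoxy-5-(2-methoxyethenyl)benzene
Conditions: MeOCH2PPh3Cl, KOtBu, THF, 0 °C to rt
Reagents that add atoms: (methoxymethyl)triphenylphosphonium chloride, COC[P+](c1ccccc1)(c1ccccc1)c1ccccc1.[Cl-]
Why: Wittig reaction of a non-enolisable aryl aldehyde with the methoxymethylene ylide (one-carbon homologation). The E/Z mixture is of no consequence because both isomers hydrolyse to the same aldehyde, and the base cannot affect C8.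

Step 5
Reactants: 9 (E/Z)-2-{[(2S)-1-[3-methoxy-4-(methoxymethoxy)phenyl]propan-2-yl]oxy}-1,3-dimethoxy-5-(2-methoxyethenyl)benzene
Product: 11 2-(4-{[(2S)-1-(4-hydroxy-3-methoxyphenyl)propan-2-yl]oxy}-3,5-dimethoxyphenyl)acetaldehyde, via MOM-protected arylacetaldehyde 10 (not isolated)
Conditions: 3 M aq. HCl, THF, 50 °C
Reagents that add atoms: water, O
Why: Acid-catalysed hydrolysis: protonation of the enol ether at the benzylic carbon gives an oxocarbenium ion that water converts into aldehyde 10, and the same acid then cleaves the aryl methoxymethyl acetal through its own oxocarbenium ion. The C8 ether is secondary and not benzylic, so it should not ionise under these conditions.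

Step 6
Reactants: 11 2-(4-{[(2S)-1-(4-hydroxy-3-methoxyphenyl)propan-2-yl]oxy}-3,5-dimethoxyphenyl)acetaldehyde
Product: 12 4-[(2S)-2-(4-allyl-2,6-dimethoxyphenoxy)propyl]-2-methoxyphenol
Conditions: Ph3PCH3Br (3.3 equiv), KOtBu (3.0 equiv), THF, 0 °C; then 11, 0 °C to rt
Reagents that add atoms: methyltriphenylphosphonium bromide, C[P+](c1ccccc1)(c1ccccc1)c1ccccc1.[Br-]
Why: Wittig methylenation; the first equivalent of ylide is consumed by the phenol O–H and the resulting phenoxide is a spectator. The small non-stabilised ylide should add to the aldehyde faster than it enolises it at 0 °C, and the terminal alkene should not migrate into conjugation under these conditions.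

## Compound list

1 | 4-bromo-2-methoxyphenol | COc1cc(Br)ccc1O | starting material
2 | 4-bromo-2-methoxy-1-(methoxymethoxy)benzene | COCOc1ccc(Br)cc1OC | intermediate
3 | (S)-2-methyloxirane ((S)-propylene oxide) | C[C@H]1CO1 | starting material
4 | [3-methoxy-4-(methoxymethoxy)phenyl]magnesium bromide | COCOc1ccc([Mg]Br)cc1OC | intermediate (not isolated)
5 | (S)-1-[3-methoxy-4-(methoxymethoxy)phenyl]propan-2-ol | O[C@@H](C)Cc1ccc(OCOC)c(OC)c1 | intermediate
6 | 4-fluoro-3,5-dimethoxybenzaldehyde | COc1cc(C=O)cc(OC)c1F | starting material
7 | potassium (S)-1-[3-methoxy-4-(methoxymethoxy)phenyl]propan-2-olate | [K+].[O-][C@@H](C)Cc1ccc(OCOC)c(OC)c1 | intermediate (not isolated)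
8 | 4-{[(2S)-1-[3-methoxy-4-(methoxymethoxy)phenyl]propan-2-yl]oxy}-3,5-dimethoxybenzaldehyde | O=Cc1cc(OC)c(O[C@@H](C)Cc2ccc(OCOC)c(OC)c2)c(OC)c1 | intermediate
9 | (E/Z)-2-{[(2S)-1-[3-methoxy-4-(methoxymethoxy)phenyl]propan-2-yl]oxy}-1,3-dimethoxy-5-(2-methoxyethenyl)benzene (mixture of alkene isomers) | COC=Cc1cc(OC)c(O[C@@H](C)Cc2ccc(OCOC)c(OC)c2)c(OC)c1 | intermediate
10 | 2-(3,5-dimethoxy-4-{[(2S)-1-[3-methoxy-4-(methoxymethoxy)phenyl]propan-2-yl]oxy}phenyl)acetaldehyde | O=CCc1cc(OC)c(O[C@@H](C)Cc2ccc(OCOC)c(OC)c2)c(OC)c1 | intermediate (not isolated)
11 | 2-(4-{[(2S)-1-(4-hydroxy-3-methoxyphenyl)propan-2-yl]oxy}-3,5-dimethoxyphenyl)acetaldehyde | O=CCc1cc(OC)c(O[C@@H](C)Cc2ccc(O)c(OC)c2)c(OC)c1 | intermediate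
12 | 4-[(2S)-2-(4-allyl-2,6-dimethoxyphenoxy)propyl]-2-methoxyphenol | C=CCc1cc(OC)c(O[C@@H](C)Cc2ccc(O)c(OC)c2)c(OC)c1 | target

## Step count and risk

Total step count: 6 steps. Longest linear sequence: 6 steps (1 → 2 → 5 → 8 → 9 → 11 → 12); 3 and 6 are purchased.

Step 3 (key step). The most likely failure is hydride transfer from the alkoxide C–H to the aldehyde, together with redox of the hemiacetal alkoxide, outrunning the substitution. The substitution is slowed because both positions ortho to the C–F carbon carry methoxy groups, which crowd C4 and donate into it. The fallback sets out from 6 and 5 and replaces the acceptor by one that cannot accept hydride or form a hemiacetal. 6 would be converted with I2 and aqueous NH3 in THF into 4-fluoro-3,5-dimethoxybenzonitrile F1. Alkoxide 7 would then displace fluoride from F1 in THF/DMF, with warming if needed, to give 4-{[(2S)-1-[3-methoxy-4-(methoxymethoxy)phenyl]propan-2-yl]oxy}-3,5-dimethoxybenzonitrile F2. Partial reduction of F2 with iBu2AlH in toluene at −78 °C and hydrolytic work-up would return the route to 8, at the cost of two extra steps.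

Step 5. The most likely failure is acid-promoted self-condensation of the enolisable arylacetaldehyde, and capture of the released formaldehyde by the electron-rich phenol ring, during the time needed for complete acetal cleavage. The fallback sets out from 8 and never forms an arylacetaldehyde. NaBH4 in methanol would give (4-{[(2S)-1-[3-methoxy-4-(methoxymethoxy)phenyl]propan-2-yl]oxy}-3,5-dimethoxyphenyl)methanol F3. PPh3 and CBr4 would convert it into 5-(bromomethyl)-2-{[(2S)-1-[3-methoxy-4-(methoxymethoxy)phenyl]propan-2-yl]oxy}-1,3-dimethoxybenzene F4. Stille coupling with Bu3SnCH=CH2 and Pd(PPh3)4 (zerovalent palladium) in toluene would give 5-allyl-2-{[(2S)-1-[3-methoxy-4-(methoxymethoxy)phenyl]propan-2-yl]oxy}-1,3-dimethoxybenzene F5. HCl in methanol would then remove the acetal and the route would arrive at 12, one step longer than the main sequence from 8.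

Step 6. The most likely failure is enolisation of the arylacetaldehyde by the basic ylide, leading to aldol oligomers and incomplete conversion; it is aggravated by the poorly soluble phenoxide. The fallback sets out from 11 and uses a less basic, more nucleophilic one-carbon reagent in a Peterson olefination. Me3SiCH2MgCl with CeCl3 in THF would add to the aldehyde to give 4-[(2S)-2-{4-[2-hydroxy-3-(trimethylsilyl)propyl]-2,6-dimethoxyphenoxy}propyl]-2-methoxyphenol F6 as a mixture of carbinol epimers. Acid-induced elimination (catalytic H2SO4, THF) would then give 12.

Step 2. The most likely failures are sluggish magnesium insertion into the electron-rich aryl bromide with biaryl homocoupling, and halide-induced opening of the epoxide to a halohydrin instead of carbon–carbon bond formation. The fallback sets out from 2 and moves the origin of the stereocentre from the chiral pool to an enzymatic reduction. Palladium-catalysed mono-alpha-arylation of acetone ([Pd(cinnamyl)Cl]2, Mor-DalPhos, Cs2CO3, acetone) would give 1-[3-methoxy-4-(methoxymethoxy)phenyl]propan-2-one F7. A Prelog-selective alcohol dehydrogenase with NADH and isopropanol would reduce it to the S alcohol, and the route would come back at 5.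

## Further compounds

F1 | step 3 | 4-fluoro-3,5-dimethoxybenzonitrile | COc1cc(C#N)cc(OC)c1F
F2 | step 3 | 4-{[(2S)-1-[3-methoxy-4-(methoxymethoxy)phenyl]propan-2-yl]oxy}-3,5-dimethoxybenzonitrile | N#Cc1cc(OC)c(O[C@@H](C)Cc2ccc(OCOC)c(OC)c2)c(OC)c1
F3 | step 5 | (4-{[(2S)-1-[3-methoxy-4-(methoxymethoxy)phenyl]propan-2-yl]oxy}-3,5-dimethoxyphenyl)methanol | OCc1cc(OC)c(O[C@@H](C)Cc2ccc(OCOC)c(OC)c2)c(OC)c1
F4 | step 5 | 5-(bromomethyl)-2-{[(2S)-1-[3-methoxy-4-(methoxymethoxy)phenyl]propan-2-yl]oxy}-1,3-dimethoxybenzene | BrCc1cc(OC)c(O[C@@H](C)Cc2ccc(OCOC)c(OC)c2)c(OC)c1
F5 | step 5 | 5-allyl-2-{[(2S)-1-[3-methoxy-4-(methoxymethoxy)phenyl]propan-2-yl]oxy}-1,3-dimethoxybenzene | C=CCc1cc(OC)c(O[C@@H](C)Cc2ccc(OCOC)c(OC)c2)c(OC)c1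
F6 | step 6 | 4-[(2S)-2-{4-[2-hydroxy-3-(trimethylsilyl)propyl]-2,6-dimethoxyphenoxy}propyl]-2-methoxyphenol (mixture of carbinol epimers) | C[Si](C)(C)CC(O)Cc1cc(OC)c(O[C@@H](C)Cc2ccc(O)c(OC)c2)c(OC)c1
F7 | step 2 | 1-[3-methoxy-4-(methoxymethoxy)phenyl]propan-2-one | CC(=O)Cc1ccc(OCOC)c(OC)c1
A1 | alternative 1 | rac-5-allyl-2-(1-chloroethoxy)-1,3-dimethoxybenzene | C=CCc1cc(OC)c(OC(C)Cl)c(OC)c1
A2 | alternative 1 | [3-methoxy-4-(triisopropylsilyloxy)benzyl]zinc chloride | Cl[Zn]Cc1ccc(O[Si](C(C)C)(C(C)C)C(C)C)c(OC)c1
A3 | alternative 1 | {4-[(2S)-2-(4-allyl-2,6-dimethoxyphenoxy)propyl]-2-methoxyphenoxy}triisopropylsilane | C=CCc1cc(OC)c(O[C@@H](C)Cc2ccc(O[Si](C(C)C)(C(C)C)C(C)C)c(OC)c2)c(OC)c1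
A4 | alternative 2 | rac-2-(4-allyl-2,6-dimethoxyphenoxy)-1-[3-methoxy-4-(methoxymethoxy)phenyl]propan-1-one | C=CCc1cc(OC)c(OC(C)C(=O)c2ccc(OCOC)c(OC)c2)c(OC)c1
A5 | alternative 2 | (1R,2S)-2-(4-allyl-2,6-dimethoxyphenoxy)-1-[3-methoxy-4-(methoxymethoxy)phenyl]propan-1-ol | C=CCc1cc(OC)c(O[C@@H](C)[C@H](O)c2ccc(OCOC)c(OC)c2)c(OC)c1
A6 | alternative 3 | (Z)-2-(4-bromo-2,6-dimethoxyphenoxy)-3-[3-methoxy-4-(methoxymethoxy)phenyl]prop-2-enoic acid | COc1cc(Br)cc(OC)c1O/C(C(=O)O)=C\c1ccc(OCOC)c(OC)c1
A7 | alternative 3 | (R)-2-(4-bromo-2,6-dimethoxyphenoxy)-3-[3-methoxy-4-(methoxymethoxy)phenyl]propanoic acid | COc1cc(Br)cc(OC)c1O[C@@H](C(=O)O)Cc1ccc(OCOC)c(OC)c1
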